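**Plan**

- Retrosynthesis: the five O–benzyl bonds are cut first (every phenol except the 5-OH is carried as a benzyl ether). Next comes the C3–C4 bond of ring C, then the O1–C2 enol ether bond, then the 7-O-benzyl bond, and last the two aryl–CH2 bonds at C6 and C8.
- Enabling feature: C4 is an aryl ketone carbon on ring A, lying between the 5-OH and O1. With C3–C4 cut it becomes the formyl carbon of a salicylaldehyde whose other ortho oxygen (O1) carries C2(Ph)=C3H2 as a 1-phenylvinyl ether, so the formyl C–H can add across that alkene.
- Forward: rings A and B and both catechol rings come from the starting materials. 2,3-Dihydroxybenzaldehyde is benzylated and reduced, two copies are attached to C3 and C5 of 2,4,6-trihydroxybenzaldehyde, the 4-OH is benzylated and one of the two equivalent ortho OH groups is vinylated. Ring C, the only ring made, closes in the penultimate step.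
- Stereochemistry: the single stereocentre C2 (S) is created in the ring closure by the chiral bisphosphine on rhodium. The closing hydrogenolysis is neutral and should leave it untouched.

Key step: step 6

Assumption: the sense of induction of BINAP in step 6 cannot be derived from a closely matching case; the ligand enantiomer that gives the 2S product is identified in a first run, and the route is written for it.

**Route**

Step 1
Reactants: 1 2,3-dihydroxybenzaldehyde
Product: 2 2,3-bis(benzyloxy)benzaldehyde
Conditions: BnBr (2.4 equiv), K2CO3, DMF, 60 °C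
Reagents that add atoms: benzyl bromide, BrCc1ccccc1
Why: Williamson etherification of both catechol hydroxyls with an excess of a reactive benzylic halide should be complete, and the non-enolisable aldehyde is inert to carbonate.

Step 2
Reactants: 2 2,3-bis(benzyloxy)benzaldehyde
Product: 3 [2,3-bis(benzyloxy)phenyl]methanol
Conditions: NaBH4, THF/MeOH, 0 °C, then water
Reagents that add atoms: none
Why: Borohydride reduction of an aryl aldehyde to the benzylic alcohol is chemoselective and leaves the benzyl ethers untouched.

Step 3
Reactants: 4 2,4,6-trihydroxybenzaldehyde; 3 [2,3-bis(benzyloxy)phenyl]methanol (2.2 equiv)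
Product: 6 3,5-bis[2,3-bis(benzyloxy)benzyl]-2,4,6-trihydroxybenzaldehyde, via mono-C-benzylated aldehyde 5 (not isolated)
Conditions: ZnCl2 (anhydrous, 2 equiv), 1,4-dioxane, 80 °C
Reagents that add atoms: none
Why: Friedel–Crafts benzylation, in which the zinc-activated alcohol ionises to a benzylic cation stabilised by its ortho alkoxy group and is captured by C3 and then C5 of the phloroglucinol nucleus, the only free ring carbons, as in the ZnCl2-mediated C-benzylation of acylphloroglucinols with ortho-oxygenated benzyl alcohols.

Step 4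
Reactants: 6 3,5-bis[2,3-bis(benzyloxy)benzyl]-2,4,6-trihydroxybenzaldehyde
Product: 7 4-(benzyloxy)-3,5-bis[2,3-bis(benzyloxy)benzyl]-2,6-dihydroxybenzaldehyde
Conditions: BnBr (1.05 equiv), NaHCO3, DMF, 50 °C
Reagents that add atoms: benzyl bromide, BrCc1ccccc1
Why: Regioselective Williamson etherification, since the 4-OH para to the formyl group is the most acidic hydroxyl and is not hydrogen-bonded to the carbonyl, so a weak base with one equivalent of halide should alkylate it in preference to the two chelated ortho hydroxyls.

Step 5
Reactants: 7 4-(benzyloxy)-3,5-bis[2,3-bis(benzyloxy)benzyl]-2,6-dihydroxybenzaldehyde; 8 alpha-bromostyrene [(1-bromoethenyl)benzene] (1.5 equiv)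
Product: 9 4-(benzyloxy)-3,5-bis[2,3-bis(benzyloxy)benzyl]-2-hydroxy-6-[(1-phenylethenyl)oxy]benzaldehyde
Conditions: CuI (10 mol%), N,N-dimethylglycine hydrochloride (30 mol%), Cs2CO3, 1,4-dioxane, 90 °C, Ar
Reagents that add atoms: none
Why: Ullmann-type copper-catalysed C–O coupling of a phenol with a vinyl bromide; the two free hydroxyls are equivalent by symmetry, and after the first coupling the remaining one is tied up in a hydrogen bond to the formyl group, which should hold the reaction at mono-vinylation.

Step 6
Reactants: 9 4-(benzyloxy)-3,5-bis[2,3-bis(benzyloxy)benzyl]-2-hydroxy-6-[(1-phenylethenyl)oxy]benzaldehyde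
Product: 10 (2S)-7-(benzyloxy)-6,8-bis[2,3-bis(benzyloxy)benzyl]-5-hydroxy-2-phenyl-2,3-dihydro-4H-chromen-4-one
Conditions: [Rh(cod)2]BF4 (5 mol%), BINAP (6 mol%, the enantiomer that gives the 2S product), K3PO4 (10 mol%), 4 Å molecular sieves, 1,2-dichloroethane, 50 °C, Ar
Reagents that add atoms: none
Why: Proposed new method: monovalent rhodium, held by the ortho phenoxide of the salicylaldehyde, inserts into the formyl C–H bond; the hydride then adds to the phenyl- and oxygen-bearing carbon of the coordinated enol ether (which becomes C2–H) while rhodium takes the terminal CH2, and reductive elimination of acyl and primary alkyl from the seven-membered rhodacycle forms C3–C4. The closest known reaction types are the rhodium–BINAP enantioselective hydroacylation of 2-(1-substituted vinyl)benzaldehydes to 3-substituted indan-1-ones and the phenoxide-directed hydroacylation of alkenes with salicylaldehydes; closure of an oxygen-tethered 1,1-disubstituted enol ether to a chroman-4-one has not been shown. Ring C closes in the endo mode (6-endo, both alkene carbons end up in the ring) by way of that seven-membered acyl–alkyl rhodacycle. The C2 stereocentre is controlled by the C2-symmetric bisphosphine, which selects the enantioface of the alkene in the hydride insertion and reductive elimination sequence, and the neutral medium gives no path for its epimerisation. The step needs regioselectivity for the six- over the five-membered ketone and chemoselectivity over decarbonylation: hydride insertion is reversible and the alternative tertiary alkyl rhodium would have to form a quaternary centre, so the primary alkyl should be the one that eliminates, while five-membered phenoxide chelation keeps the acyl rhodium hydride coordinatively saturated. The catalytic K3PO4 lets the phenoxide bind without leaving HBF4 free to hydrolyse the acid-labile enol ether.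

Step 7
Reactants: 10 (2S)-7-(benzyloxy)-6,8-bis[2,3-bis(benzyloxy)benzyl]-5-hydroxy-2-phenyl-2,3-dihydro-4H-chromen-4-one
Product: 11 (2S)-6,8-bis(2,3-dihydroxybenzyl)-5,7-dihydroxy-2-phenyl-2,3-dihydro-4H-chromen-4-one (CNP0059702.1)
Conditions: H2 (1 atm), 10% Pd/C, EtOAc/MeOH, rt, stopped after uptake of five equivalents
Reagents that add atoms: none
Why: Catalytic hydrogenolysis of the five benzyl aryl ethers is much faster at atmospheric pressure than cleavage of the diarylmethane C–C bonds or the ring C2–O bond, and being neutral it should not open the flavanone or racemise C2.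

**Compound list**

1 | 2,3-dihydroxybenzaldehyde | O=Cc1cccc(O)c1O | starting material
2 | 2,3-bis(benzyloxy)benzaldehyde | O=Cc1cccc(OCc2ccccc2)c1OCc1ccccc1 | intermediate
3 | [2,3-bis(benzyloxy)phenyl]methanol | OCc1cccc(OCc2ccccc2)c1OCc1ccccc1 | intermediate
4 | 2,4,6-trihydroxybenzaldehyde | O=Cc1c(O)cc(O)cc1O | starting material
5 | 3-[2,3-bis(benzyloxy)benzyl]-2,4,6-trihydroxybenzaldehyde | O=Cc1c(O)cc(O)c(Cc2cccc(OCc3ccccc3)c2OCc2ccccc2)c1O | intermediate
6 | 3,5-bis[2,3-bis(benzyloxy)benzyl]-2,4,6-trihydroxybenzaldehyde | O=Cc1c(O)c(Cc2cccc(OCc3ccccc3)c2OCc2ccccc2)c(O)c(Cc2cccc(OCc3ccccc3)c2OCc2ccccc2)c1O | intermediate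
7 | 4-(benzyloxy)-3,5-bis[2,3-bis(benzyloxy)benzyl]-2,6-dihydroxybenzaldehyde | O=Cc1c(O)c(Cc2cccc(OCc3ccccc3)c2OCc2ccccc2)c(OCc2ccccc2)c(Cc2cccc(OCc3ccccc3)c2OCc2ccccc2)c1O | intermediate
8 | alpha-bromostyrene [(1-bromoethenyl)benzene] | C=C(Br)c1ccccc1 | starting material
9 | 4-(benzyloxy)-3,5-bis[2,3-bis(benzyloxy)benzyl]-2-hydroxy-6-[(1-phenylethenyl)oxy]benzaldehyde | O=Cc1c(OC(=C)c2ccccc2)c(Cc2cccc(OCc3ccccc3)c2OCc2ccccc2)c(OCc2ccccc2)c(Cc2cccc(OCc3ccccc3)c2OCc2ccccc2)c1O | intermediate
10 | (2S)-7-(benzyloxy)-6,8-bis[2,3-bis(benzyloxy)benzyl]-5-hydroxy-2-phenyl-2,3-dihydro-4H-chromen-4-one | O=C1C[C@@H](c2ccccc2)Oc2c(Cc3cccc(OCc4ccccc4)c3OCc3ccccc3)c(OCc3ccccc3)c(Cc3cccc(OCc4ccccc4)c3OCc3ccccc3)c(O)c21 | intermediate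
11 | (2S)-6,8-bis(2,3-dihydroxybenzyl)-5,7-dihydroxy-2-phenyl-2,3-dihydro-4H-chromen-4-one | O=C1C[C@@H](c2ccccc2)Oc2c(Cc3cccc(O)c3O)c(O)c(Cc3cccc(O)c3O)c(O)c21 | target

**Step count**

Total step count: 7. Longest linear sequence: 7 steps (steps 1 to 7, from 1 to 11).

**Steps most likely to fail**

Step 6 (carries the label). The acyl rhodium hydride may lose carbon monoxide, closure may go to the five-membered ketone, the enol ether may hydrolyse, or enantioface discrimination may be poor. The fallback uses known chemistry and sets out from 3 together with commercial 2,4,6-trihydroxyacetophenone. Friedel–Crafts benzylation as in step 3 (ZnCl2, dioxane) should give 1-{3,5-bis[2,3-bis(benzyloxy)benzyl]-2,4,6-trihydroxyphenyl}ethanone F1. Selective benzylation of its 4-OH (BnBr, NaHCO3, DMF) should give 1-{4-(benzyloxy)-3,5-bis[2,3-bis(benzyloxy)benzyl]-2,6-dihydroxyphenyl}ethanone F2. Claisen–Schmidt condensation with benzaldehyde (KOH, EtOH) should give (E)-1-{4-(benzyloxy)-3,5-bis[2,3-bis(benzyloxy)benzyl]-2,6-dihydroxyphenyl}-3-phenylprop-2-en-1-one F3. Enantioselective intramolecular oxa-Michael addition of this chalcone under a cinchona-alkaloid-derived bifunctional base, with enantiomeric enrichment by crystallisation or chromatography on a chiral phase if needed, brings the sequence back to the route at 10; either ortho hydroxyl gives the same flavanone.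

Step 5. Coupling may be slow at a hindered, hydrogen-bonded phenol, the vinyl bromide may lose HBr to give phenylacetylene, and the salicylaldehyde may sequester copper. The fallback sets out from 7. Mitsunobu etherification with 2-bromo-1-phenylethanol (PPh3, DIAD, THF, 0 °C to rt) should give racemic 4-(benzyloxy)-3,5-bis[2,3-bis(benzyloxy)benzyl]-2-(2-bromo-1-phenylethoxy)-6-hydroxybenzaldehyde F4. Its only beta hydrogen is the benzylic methine, so E2 dehydrobromination with KOtBu (THF, 0 °C) can only give the 1-phenylvinyl ether; the sequence returns to the route at 9.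

Step 3. The second benzylation may stall, the formylphloroglucinol may self-condense under the Lewis acid, or O-benzyl groups may migrate. The fallback sets out from 3. PBr3 (CH2Cl2, 0 °C) should give 2,3-bis(benzyloxy)benzyl bromide F5. Two equivalents of F5 are then used for C-alkylation of the phenoxide of 4 in a protic basic medium (aqueous KOH, 0 °C), the classical C-alkylation of acylphloroglucinol anions with benzylic and allylic halides, and the sequence returns to the route at 6.

**Further compounds**

F1 | step 6 | 1-{3,5-bis[2,3-bis(benzyloxy)benzyl]-2,4,6-trihydroxyphenyl}ethanone | CC(=O)c1c(O)c(Cc2cccc(OCc3ccccc3)c2OCc2ccccc2)c(O)c(Cc2cccc(OCc3ccccc3)c2OCc2ccccc2)c1O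
F2 | step 6 | 1-{4-(benzyloxy)-3,5-bis[2,3-bis(benzyloxy)benzyl]-2,6-dihydroxyphenyl}ethanone | CC(=O)c1c(O)c(Cc2cccc(OCc3ccccc3)c2OCc2ccccc2)c(OCc2ccccc2)c(Cc2cccc(OCc3ccccc3)c2OCc2ccccc2)c1O
F3 | step 6 | (E)-1-{4-(benzyloxy)-3,5-bis[2,3-bis(benzyloxy)benzyl]-2,6-dihydroxyphenyl}-3-phenylprop-2-en-1-one | O=C(/C=C/c1ccccc1)c1c(O)c(Cc2cccc(OCc3ccccc3)c2OCc2ccccc2)c(OCc2ccccc2)c(Cc2cccc(OCc3ccccc3)c2OCc2ccccc2)c1O
F4 | step 5 | racemic 4-(benzyloxy)-3,5-bis[2,3-bis(benzyloxy)benzyl]-2-(2-bromo-1-phenylethoxy)-6-hydroxybenzaldehyde | O=Cc1c(OC(CBr)c2ccccc2)c(Cc2cccc(OCc3ccccc3)c2OCc2ccccc2)c(OCc2ccccc2)c(Cc2cccc(OCc3ccccc3)c2OCc2ccccc2)c1O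
F5 | step 3 | 2,3-bis(benzyloxy)benzyl bromide | BrCc1cccc(OCc2ccccc2)c1OCc1ccccc1
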